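**Retrosynthetic overview**
1. Target 13 comes from 12 by removing two MOM groups. Nothing else changes in the last step.
2. The key disconnection is C6–C1''. Compound 12 comes from the 5-O-geranyl ether 10 by a [1,3]-sigmatropic O-to-C shift: C6 is the only free carbon next to O5, and the E-alkene of geraniol 9 is carried through. Ether 10 comes from 8 and 9 (Mitsunobu).
3. C2 is bought in (2R,3R)-dihydromyricetin 1. Compound 8 comes from 6 by SmI2 removal of the 3-acetoxy group; the spatial arrangement at C2 is unchanged and only the descriptor goes from R to S.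
4. The B-ring pattern in 5 comes from 1 by a transient 4',5'-boronate, MOM protection of 7-OH and 3'-OH, then O-methylation of the released catechol.
5. Rings A, B and C all come ready-made in 1; no ring is formed in the route.

Assumption: commercial vine-tea (+)-dihydromyricetin is taken as the enantiopure (2R,3R) form, checked by chiral HPLC before use.

**Step 1**
Reactants: 1 (+)-dihydromyricetin
Product: 4 (2R,3R)-3,5,4',5'-tetrahydroxy-7,3'-bis(methoxymethoxy)flavanone, via phenylboronate 2 (not isolated), via bis-MOM phenylboronate 3 (not isolated)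
Conditions: PhB(OH)2 (1.05 equiv), 4 Å MS, THF, rt; then MOMCl (2.2 equiv), i-Pr2NEt, 0 °C; then H2O–MeOH, rt
Reagents that add atoms: chloromethyl methyl ether (MOMCl), COCCl; phenylboronic acid, OB(O)c1ccccc1 (held only in 2 and 3, released again on hydrolysis)
Why: Cyclic boronate formation ties up two adjacent B-ring hydroxyls (either pair is equivalent by symmetry), so O-alkylation with MOMCl reaches only the acidic 7-OH and the one remaining lateral B-ring OH, while the hydrogen-bonded 5-OH and the secondary 3-OH stay free and no stereocentre is touched.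

**Step 2**
Reactants: 4 (2R,3R)-3,5,4',5'-tetrahydroxy-7,3'-bis(methoxymethoxy)flavanone
Product: 5 (2R,3R)-3,5-dihydroxy-4',5'-dimethoxy-7,3'-bis(methoxymethoxy)flavanone
Conditions: TMSCHN2 (2.5 equiv), i-Pr2NEt (cat.), MeCN–MeOH 9:1, 0 °C to rt
Reagents that add atoms: (trimethylsilyl)diazomethane, C[Si](C)(C)C=[N+]=[N-]
Why: In this diazoalkane O-methylation only the two free catechol hydroxyls are acidic enough to react, the chelated 5-OH and the 3-OH are inert, and the near-neutral medium cannot epimerise C2 or C3.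

**Step 3**
Reactants: 5 (2R,3R)-3,5-dihydroxy-4',5'-dimethoxy-7,3'-bis(methoxymethoxy)flavanone
Product: 6 (2R,3R)-3-acetoxy-5-hydroxy-4',5'-dimethoxy-7,3'-bis(methoxymethoxy)flavanone
Conditions: Ac2O (1.1 equiv), pyridine, 0 °C
Reagents that add atoms: acetic anhydride, CC(=O)OC(C)=O
Why: In this chemoselective O-acylation the secondary 3-OH reacts faster than the 5-OH, which is locked in a hydrogen bond to the C4 carbonyl, and the acetate makes C3–O a leaving group for step 4.

**Step 4**
Reactants: 6 (2R,3R)-3-acetoxy-5-hydroxy-4',5'-dimethoxy-7,3'-bis(methoxymethoxy)flavanone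
Product: 8 (2S)-5-hydroxy-4',5'-dimethoxy-7,3'-bis(methoxymethoxy)flavanone, via samarium enolate 7 (not isolated)
Conditions: SmI2 (2.5 equiv), THF–MeOH, −78 °C; aq NH4Cl
Reagents that add atoms: samarium diiodide, I[Sm]I (its atoms sit only in 7, none stays in 8)
Why: SmI2 reductive cleavage of an α-acyloxy ketone expels acetate by two single-electron transfers, MeOH and the neighbouring 5-OH protonate enolate 7 at −78 °C before it can eject the C2 aryloxide, and so C2 keeps its bought configuration and is called S only because C3 has lost its oxygen.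

**Step 5**
Reactants: 8 (2S)-5-hydroxy-4',5'-dimethoxy-7,3'-bis(methoxymethoxy)flavanone; 9 geraniol
Product: 10 (2S)-5-[(E)-geranyloxy]-4',5'-dimethoxy-7,3'-bis(methoxymethoxy)flavanone
Conditions: PPh3, DIAD, THF, 0 °C to rt
Reagents that add atoms: none
Why: In this Mitsunobu etherification the only free acidic OH (5-OH) displaces the activated primary allylic oxygen of 9 by SN2, so the E-alkene is kept and no strong base is present that could open ring C.

**Step 6**
Reactants: 10 (2S)-5-[(E)-geranyloxy]-4',5'-dimethoxy-7,3'-bis(methoxymethoxy)flavanone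
Product: 12 (2S)-6-[(E)-geranyl]-5-hydroxy-4',5'-dimethoxy-7,3'-bis(methoxymethoxy)flavanone, via cyclohexadienone 11 (not isolated)
Conditions: Florisil (activated magnesium silicate, MgSiO3), toluene, reflux
Reagents that add atoms: none
Why: In this Florisil-promoted [1,3]-sigmatropic O-to-C shift of a carbonyl-flanked aryl allyl ether the surface binds the C4=O/O5 pair, C1'' moves from O5 to C6 (the only hydrogen-bearing carbon next to O5) without allylic inversion so the E-alkene is retained, dienone 11 enolises to the chelated phenol, and C2 takes no part.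

**Step 7**
Reactants: 12 (2S)-6-[(E)-geranyl]-5-hydroxy-4',5'-dimethoxy-7,3'-bis(methoxymethoxy)flavanone
Product: 13 (2S)-6-[(E)-geranyl]-5,7,3'-trihydroxy-4',5'-dimethoxyflavanone (CNP0228243.1)
Conditions: HCl (3 M aq, cat.), MeOH, 45 °C, short reaction time
Reagents that add atoms: none
Why: Acid-catalysed transacetalisation cleaves both aryl MOM acetals, and under this brief mild acid treatment the flavanone does not racemise and the geranyl chain does not cyclise onto the neighbouring phenols.

**Compound list**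
1 | (+)-dihydromyricetin, (2R,3R)-3,5,7,3',4',5'-hexahydroxyflavanone | Oc1cc([C@@H]2[C@@H](O)C(=O)c3c(cc(O)cc3O)O2)cc(O)c1O | starting material
2 | dihydromyricetin 4',5'-O-phenylboronate (formed in the flask) | Oc1cc([C@@H]2[C@@H](O)C(=O)c3c(cc(O)cc3O)O2)cc4OB(c5ccccc5)Oc14 | intermediate
3 | 7,3'-di-O-MOM-dihydromyricetin 4',5'-O-phenylboronate (formed in the flask) | COCOc1cc([C@@H]2[C@@H](O)C(=O)c3c(cc(OCOC)cc3O)O2)cc4OB(c5ccccc5)Oc14 | intermediate
4 | (2R,3R)-3,5,4',5'-tetrahydroxy-7,3'-bis(methoxymethoxy)flavanone | COCOc1cc([C@@H]2[C@@H](O)C(=O)c3c(cc(OCOC)cc3O)O2)cc(O)c1O | intermediate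
5 | (2R,3R)-3,5-dihydroxy-4',5'-dimethoxy-7,3'-bis(methoxymethoxy)flavanone | COCOc1cc([C@@H]2[C@@H](O)C(=O)c3c(cc(OCOC)cc3O)O2)cc(OC)c1OC | intermediate
6 | (2R,3R)-3-acetoxy-5-hydroxy-4',5'-dimethoxy-7,3'-bis(methoxymethoxy)flavanone | COCOc1cc([C@@H]2[C@@H](OC(C)=O)C(=O)c3c(cc(OCOC)cc3O)O2)cc(OC)c1OC | intermediate
7 | C3=C4 samarium enolate of 8, O–SmI2 (formed in the flask) | COCOc1cc([C@@H]2C=C(O[Sm](I)I)c3c(cc(OCOC)cc3O)O2)cc(OC)c1OC | intermediate
8 | (2S)-5-hydroxy-4',5'-dimethoxy-7,3'-bis(methoxymethoxy)flavanone | COCOc1cc([C@@H]2CC(=O)c3c(cc(OCOC)cc3O)O2)cc(OC)c1OC | intermediate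
9 | geraniol, (E)-3,7-dimethylocta-2,6-dien-1-ol | OC/C=C(\C)CCC=C(C)C | starting material
10 | (2S)-5-[(E)-geranyloxy]-4',5'-dimethoxy-7,3'-bis(methoxymethoxy)flavanone | COCOc1cc([C@@H]2CC(=O)c3c(cc(OCOC)cc3OC/C=C(\C)CCC=C(C)C)O2)cc(OC)c1OC | intermediate
11 | 6-geranyl-6H-cyclohexadien-5-one tautomer of 12, C6 unassigned (formed in the flask) | COCOc1cc([C@@H]2CC(=O)C3=C(C=C(OCOC)C(C/C=C(\C)CCC=C(C)C)C3=O)O2)cc(OC)c1OC | intermediate
12 | (2S)-6-[(E)-geranyl]-5-hydroxy-4',5'-dimethoxy-7,3'-bis(methoxymethoxy)flavanone | COCOc1cc([C@@H]2CC(=O)c3c(cc(OCOC)c(C/C=C(\C)CCC=C(C)C)c3O)O2)cc(OC)c1OC | intermediate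
13 | (2S)-6-[(E)-geranyl]-5,7,3'-trihydroxy-4',5'-dimethoxyflavanone | COc1cc([C@@H]2CC(=O)c3c(cc(O)c(C/C=C(\C)CCC=C(C)C)c3O)O2)cc(O)c1OC | target

**Totals**
Total step count: 7. Longest linear sequence: 7 steps, from 1.

**Steps most likely to fail**

Step 6 is the weakest point. The ether may simply lose its geranyl group and return 8. Part of the material may end up geranylated at C8, or as the inverted 6-substituent by a competing [3,3] path. Hot Florisil could also erode the ee at C2, which is checked by chiral HPLC on 12. The fallback sets out from 8. Iodination ortho to the free 5-OH (BnMe3N·ICl2, CaCO3, CH2Cl2–MeOH, rt) gives the (2S)-6-iodoflavanone F1. F1 is joined in a Stille coupling (Pd(PPh3)4, DMF, 80 °C) to (E)-geranyltributylstannane F2, itself made from geranyl chloride and Bu3SnLi. This comes back to the route at 12.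

Step 1 is next. The boronate may not hold during alkylation, which would put MOM on the central B-ring oxygen, and over-alkylation at 3-OH is possible. The fallback sets out from 1 and uses an isolable mask instead of a transient one. Ph2CCl2 and i-Pr2NEt in MeCN at 60 °C give the dihydromyricetin 4',5'-O-diphenylmethylene ketal F3. MOMCl and i-Pr2NEt convert it into the 7,3'-di-O-MOM diphenylmethylene ketal F4. Hydrogenolysis (H2, Pd/C, THF–MeOH, rt; no alkene is present yet) frees the catechol and comes back to the route at 4.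

Step 4 is third. Enolate 7 could eject the C2 aryloxide to give the chalcone, which would reclose as a racemate, or the aryl ketone could be over-reduced. The fallback sets out from 5, bypassing 6, and swaps the ionic pathway for a radical one. 1,1'-Thiocarbonyldiimidazole in THF at 60 °C gives the 3-O-(imidazol-1-ylthiocarbonyl) derivative F5. Barton–McCombie deoxygenation (Bu3SnH, AIBN, toluene, 80 °C) removes the C3 oxygen through an α-keto radical that leaves C2 alone. This comes back to the route at 8.

**Further compounds**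
F1 | step 6 | (2S)-5-hydroxy-6-iodo-4',5'-dimethoxy-7,3'-bis(methoxymethoxy)flavanone | COCOc1cc([C@@H]2CC(=O)c3c(cc(OCOC)c(I)c3O)O2)cc(OC)c1OC
F2 | step 6 | (E)-geranyltributylstannane | CCCC[Sn](CCCC)(CCCC)C/C=C(\C)CCC=C(C)C
F3 | step 1 | (2R,3R)-dihydromyricetin 4',5'-O-diphenylmethylene ketal | Oc1cc([C@@H]2[C@@H](O)C(=O)c3c(cc(O)cc3O)O2)cc4OC(c5ccccc5)(c5ccccc5)Oc14
F4 | step 1 | (2R,3R)-7,3'-di-O-MOM-dihydromyricetin 4',5'-O-diphenylmethylene ketal | COCOc1cc([C@@H]2[C@@H](O)C(=O)c3c(cc(OCOC)cc3O)O2)cc4OC(c5ccccc5)(c5ccccc5)Oc14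
F5 | step 4 | (2R,3R)-5-hydroxy-3-(imidazol-1-ylthiocarbonyloxy)-4',5'-dimethoxy-7,3'-bis(methoxymethoxy)flavanone | COCOc1cc([C@@H]2[C@@H](OC(=S)n4ccnc4)C(=O)c3c(cc(OCOC)cc3O)O2)cc(OC)c1OC
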